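Ring C (the 1,4-dioxane) is disconnected at the benzylic C2–O1 bond, O1 being the ring-B oxygen para to the acrylic acid chain. The key step exploits the 4-hydroxy-3-methoxyphenyl ring A on C2: its para-OH lets DDQ dehydrogenate a plain benzylic CH2 to a para-quinone methide, which the adjacent ring-B phenol O1 captures by 6-exo-trig oxa-1,6-addition. One operation thus converts a C–H into the C2–O1 bond, closes ring C and sets C2 trans to the existing C3 centre. The precursor is an acyclic (S)-2-aryloxy-3-arylpropan-1-ol with a single stereocentre, built from (R)-benzyl glycidyl ether by aryl-Grignard epoxide opening and Mitsunobu inversion.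

Key step: step 4

Assumption: compounds 1, 2, 5 and 10 are taken as purchasable; if 1 had to be made, it is one O-benzylation of 4-bromo-2-methoxyphenol.

Step 1
Reactants: 1 1-(benzyloxy)-4-bromo-2-methoxybenzene; 2 (R)-benzyl glycidyl ether
Product: 4 (2R)-1-(benzyloxy)-3-[4-(benzyloxy)-3-methoxyphenyl]propan-2-ol, via arylmagnesium bromide 3 (not isolated)
Conditions: Mg, THF, 40 °C; then CuI (10 mol%), 2, −30 → 0 °C; 1 M HCl
Reagents that add atoms: none
Why: Copper-catalysed Grignard opening of a terminal epoxide proceeds by SN2 attack at the unsubstituted carbon, so the stereocentre of 2 is not touched and is carried into 4 as the (R)-carbinol.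

Step 2
Reactants: 4 (2R)-1-(benzyloxy)-3-[4-(benzyloxy)-3-methoxyphenyl]propan-2-ol; 5 4-(benzyloxy)-3-hydroxybenzaldehyde
Product: 6 4-(benzyloxy)-3-({(2S)-1-(benzyloxy)-3-[4-(benzyloxy)-3-methoxyphenyl]propan-2-yl}oxy)benzaldehyde
Conditions: PPh3, DIAD, THF, 0 °C → rt
Reagents that add atoms: none
Why: Mitsunobu etherification, in which the only free phenol of 5 (the oxygen meta to CHO, the para oxygen being blocked as benzyl ether) displaces the alkoxyphosphonium by SN2 with inversion, so the (R)-carbinol becomes the (S)-aryl ether carbon that is the future C3.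

Step 3
Reactants: 6 4-(benzyloxy)-3-({(2S)-1-(benzyloxy)-3-[4-(benzyloxy)-3-methoxyphenyl]propan-2-yl}oxy)benzaldehyde
Product: 7 4-hydroxy-3-{[(2S)-1-hydroxy-3-(4-hydroxy-3-methoxyphenyl)propan-2-yl]oxy}benzaldehyde
Conditions: BCl3 (6 equiv), C6HMe5 (9 equiv), CH2Cl2, −78 → −20 °C; then H2O
Reagents that add atoms: none
Why: Lewis-acid debenzylation with pentamethylbenzene as a non-basic benzyl-cation scavenger should cleave the two aryl benzyl ethers and the primary alkyl benzyl ether without hydrogen, so the aldehyde survives and no bond at the stereocentre is broken.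

Step 4
Reactants: 7 4-hydroxy-3-{[(2S)-1-hydroxy-3-(4-hydroxy-3-methoxyphenyl)propan-2-yl]oxy}benzaldehyde
Product: 9 (2R,3R)-2-(4-hydroxy-3-methoxyphenyl)-3-(hydroxymethyl)-2,3-dihydro-1,4-benzodioxine-6-carbaldehyde, via para-quinone methide 8 (not isolated)
Conditions: DDQ (1.05 equiv), dry 1,4-dioxane, 15 °C → rt
Reagents that add atoms: none
Why: DDQ abstracts hydride from the only para-hydroxybenzylic CH2 (on ring A) and the phenol proton is lost, giving para-quinone methide 8, whose exocyclic carbon is attacked by the ring-B phenol oxygen in an oxa-1,6-conjugate addition that rearomatises ring A. The closest known reaction type is the DDQ dehydrogenative cyclisation of 4-hydroxyphenyl-alkanes that carry an internal OH, as in flavan formation from 1,3-diarylpropanes and tetrahydrofuran formation in lignans. Ring C closes in a 6-exo-trig mode. The new C2 centre is controlled by the C3 centre: the half-chair with aryl and CH2OH both pseudo-equatorial leads to the trans (2R,3R) isomer, and the acidic DDQH2 formed should keep the addition reversible so that the more stable trans isomer accumulates. The step needs chemoselective oxidation of ring A, secured because ring B is deactivated by its formyl group and only 1.05 equiv of DDQ is used to spare the product, and it needs capture by the phenol in preference to the CH2OH group (4-exo, strained) or to tautomerisation to an enol ether, secured by the ortho placement of the phenol next to the ether oxygen.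

Step 5
Reactants: 9 (2R,3R)-2-(4-hydroxy-3-methoxyphenyl)-3-(hydroxymethyl)-2,3-dihydro-1,4-benzodioxine-6-carbaldehyde; 10 malonic acid
Product: 12 (E)-3-[(2R,3R)-2-(4-hydroxy-3-methoxyphenyl)-3-(hydroxymethyl)-2,3-dihydro-1,4-benzodioxin-6-yl]prop-2-enoic acid, via arylidenemalonic acid 11 (not isolated)
Conditions: pyridine, piperidine (cat.), 70 °C; then dilute HCl
Reagents that add atoms: none
Why: Knoevenagel–Doebner condensation, in which arylidenemalonic acid 11 decarboxylates in pyridine to the (E)-cinnamic acid, while the non-enolisable C2 and C3 centres, the phenol and the primary alcohol are not engaged.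

Compound list
1 | 1-(benzyloxy)-4-bromo-2-methoxybenzene | COc1cc(Br)ccc1OCc1ccccc1 | starting material
2 | (R)-benzyl glycidyl ether, (2R)-2-[(benzyloxy)methyl]oxirane | C1O[C@H]1COCc1ccccc1 | starting material
3 | [4-(benzyloxy)-3-methoxyphenyl]magnesium bromide | COc1cc([Mg]Br)ccc1OCc1ccccc1 | intermediate
4 | (2R)-1-(benzyloxy)-3-[4-(benzyloxy)-3-methoxyphenyl]propan-2-ol | COc1cc(C[C@@H](O)COCc2ccccc2)ccc1OCc1ccccc1 | intermediate
5 | 4-(benzyloxy)-3-hydroxybenzaldehyde | O=Cc1ccc(OCc2ccccc2)c(O)c1 | starting material
6 | 4-(benzyloxy)-3-({(2S)-1-(benzyloxy)-3-[4-(benzyloxy)-3-methoxyphenyl]propan-2-yl}oxy)benzaldehyde | COc1cc(C[C@H](Oc2cc(C=O)ccc2OCc2ccccc2)COCc2ccccc2)ccc1OCc1ccccc1 | intermediate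
7 | 4-hydroxy-3-{[(2S)-1-hydroxy-3-(4-hydroxy-3-methoxyphenyl)propan-2-yl]oxy}benzaldehyde | COc1cc(C[C@H](Oc2cc(C=O)ccc2O)CO)ccc1O | intermediate
8 | 4-hydroxy-3-{[(2S)-1-hydroxy-3-(3-methoxy-4-oxocyclohexa-2,5-dien-1-ylidene)propan-2-yl]oxy}benzaldehyde (para-quinone methide) | COC1=CC(=C[C@H](Oc2cc(C=O)ccc2O)CO)C=CC1=O | intermediate
9 | (2R,3R)-2-(4-hydroxy-3-methoxyphenyl)-3-(hydroxymethyl)-2,3-dihydro-1,4-benzodioxine-6-carbaldehyde | COc1cc([C@H]2Oc3ccc(C=O)cc3O[C@@H]2CO)ccc1O | intermediate
10 | malonic acid | O=C(O)CC(=O)O | starting material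
11 | 2-{[(2R,3R)-2-(4-hydroxy-3-methoxyphenyl)-3-(hydroxymethyl)-2,3-dihydro-1,4-benzodioxin-6-yl]methylidene}propanedioic acid | COc1cc([C@H]2Oc3ccc(C=C(C(=O)O)C(=O)O)cc3O[C@@H]2CO)ccc1O | intermediate
12 | (E)-3-[(2R,3R)-2-(4-hydroxy-3-methoxyphenyl)-3-(hydroxymethyl)-2,3-dihydro-1,4-benzodioxin-6-yl]prop-2-enoic acid | COc1cc([C@H]2Oc3ccc(/C=C/C(=O)O)cc3O[C@@H]2CO)ccc1O | target

Total step count: 5. Longest linear sequence: 5 steps (1 → 4 → 6 → 7 → 9 → 12).

Steps most likely to fail

Step 4 (key step). The product's own C2–H could be oxidised by DDQ, the quinone methide could tautomerise to an enol ether (which would erase the C3 centre), or the ring could close with low trans selectivity. Fallback: setting out from 7, DDQ in MeOH/CH2Cl2 at 0 °C lets the solvent trap the quinone methide at once, giving the benzylic methyl ether 4-hydroxy-3-{[(2R)-3-hydroxy-1-(4-hydroxy-3-methoxyphenyl)-1-methoxypropan-2-yl]oxy}benzaldehyde F1 (both epimers at the methoxy carbon, same spatial arrangement at the aryloxy carbon), which is isolated. Catalytic TsOH in CH2Cl2 at rt, with no oxidant present, then ionises the benzylic ether and closes ring C under thermodynamic control with loss of methanol, coming back to the route at 9.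

Step 2. Substitution at the hindered secondary centre could be sluggish, or the alkoxyphosphonium could eliminate towards the conjugated aryl-propene. Fallback: setting out from 4, MsCl/Et3N in CH2Cl2 at 0 °C gives the sulfonate (2R)-1-(benzyloxy)-3-[4-(benzyloxy)-3-methoxyphenyl]propan-2-yl methanesulfonate F2. The pre-formed caesium phenoxide of 5 (Cs2CO3, DMF, 60 °C) displaces it by SN2 with inversion, coming back to the route at 6.

Step 5. In hot amine base the para-hydroxybenzyl aryl ether could open reversibly by retro-oxa-1,6-addition, with epimerisation at C2 or capture of the quinone methide by piperidine, and the primary alcohol could be acylated by malonic acid. Fallback: setting out from 9, Wittig olefination with the stabilised ylide Ph3P=CHCO2Me in CH2Cl2 at rt gives the ester methyl (E)-3-[(2R,3R)-2-(4-hydroxy-3-methoxyphenyl)-3-(hydroxymethyl)-2,3-dihydro-1,4-benzodioxin-6-yl]prop-2-enoate F3. LiOH in THF/H2O at rt followed by acidification then releases the acid, coming back to the route at 12.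

Further compounds
F1 | step 4 | 4-hydroxy-3-{[(2R)-3-hydroxy-1-(4-hydroxy-3-methoxyphenyl)-1-methoxypropan-2-yl]oxy}benzaldehyde | COc1cc(C(OC)[C@H](Oc2cc(C=O)ccc2O)CO)ccc1O
F2 | step 2 | (2R)-1-(benzyloxy)-3-[4-(benzyloxy)-3-methoxyphenyl]propan-2-yl methanesulfonate | COc1cc(C[C@@H](OS(C)(=O)=O)COCc2ccccc2)ccc1OCc1ccccc1
F3 | step 5 | methyl (E)-3-[(2R,3R)-2-(4-hydroxy-3-methoxyphenyl)-3-(hydroxymethyl)-2,3-dihydro-1,4-benzodioxin-6-yl]prop-2-enoate | COc1cc([C@H]2Oc3ccc(/C=C/C(=O)OC)cc3O[C@@H]2CO)ccc1O
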